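Target is what substrate and coupling partner give over free catalyst, and its isomer grows beside it, so you want the share of target in that pair in violet, amber and red at the asked time.

the same everywhere: substrate 0.010 M
- epsilon: coupling partner 0.040 M; free catalyst 51 µM; run made earlier
- zeta: coupling partner 0.040 M; free catalyst 710 µM; run made earlier
- violet: coupling partner 0.0400 M; free catalyst 100 µM; time 2.0 min
- amber: coupling partner 0.0400 M; free catalyst 300 µM; time 2.0 min
- red: coupling partner 0.0400 M; free catalyst 1000 µM; time 2.0 min

| run | time / s | target / % | isomer of the product / % |
|---|---|---|---|
| epsilon | 10.0 | 15 | 3 |
| epsilon | 15.0 | 22 | 3 |
| epsilon | 40.0 | 44 | 14 |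
| epsilon | 80.0 | 45 | 31 |
| zeta | 20.0 | 78 | 18 |
| zeta | 40.0 | 60 | 34 |
| zeta | 60.0 | 55 | 42 |
| zeta | 80.0 | 54 | 39 |

(standard deviation of a reading: 2 percentage points)

- share of target in all that became target or isomer of the product for violet, amber, red, in this order
- the course of these numbers from the first flask to the last (rises all the way / falls all the way / rises, then falls / hardly changes / falls, then rises)

- the numbers in the tables scatter by 2 percentage points (one standard deviation)
- "hardly changes" means that all values lie within two and a half points (for a concentration: within two and a half percent of the largest)

1. Take the share of target in the pair, as fractions of the charge. It ignores how much pair has formed. In zeta, at equal time steps, it reads 81.3%, 63.8% and 56.7%.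

2. If the share behaves like a first-order lag, each drop is a fixed factor of the one before, and the logarithm of that factor over the step gives a reading, with the scatter of the zeta run, of 0.0447 s⁻¹. Call this the relaxation rate, the rate at which the gap between the share and its plateau closes. Integrated, the gap left after a time is the exponential of minus rate times time, which halves every 15.5 s.

3. At 2.0 min that leaves 0.470% of the gap. But the pair is not all made at the start, and late target has had less time. In epsilon the pair reaches 58.0% at 40.0 s. If the making keeps that average pace and scales with free catalyst, I estimate that violet finishes near 35.2 s. Its youngest target then keeps 2.26% of its gap, so this objection falls away. Amber and red hold more free catalyst than violet.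

4. A harder objection concerns the plateau. The late zeta shares, 56.7% and 58.1%, look flat, yet the closed form leaves 6.85% and 2.80% of a gap that starts from a share of one. Removing that gap gives a plateau (thermodynamic control) read near 55.2% in zeta, with the scatter of its readings, and that is my estimate for violet, amber and red.

5. The forecast gives 58%, 57% and 57%, so hardly changes, since “it plateaus near 57%”. My reckoning gives the same shape at a lower height.

The flasks give 52.4%, 52.2% and 52.1%: hardly changes.

    2 substrate → self-condensation product (k = 1.37 M⁻¹ s⁻¹)
    catalyst intermediate B → free catalyst + target (k = 7.68 s⁻¹)
    substrate + free catalyst → catalyst intermediate A (k = 6840 M⁻¹ s⁻¹)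
    catalyst intermediate B → spent catalyst (k = 0.00832 s⁻¹)
    target ⇌ isomer of the product (K = 0.936, k = 0.0190 s⁻¹)
    coupling partner + catalyst intermediate A → catalyst intermediate B (k = 210 M⁻¹ s⁻¹)

The constants of the step between target and its isomer put the plateau at 51.7%. Over the last minute, from 1.00 min to 2.0 min, the relaxation rate read in zeta shrinks a gap to 6.84%. Violet's gap to that plateau shrank to 9.53%, and red's to 9.20%. The plateau comes from the undoing of isomer of the product into target: red without that step ends at 10.5% instead of 52.1%.

The runs come from a simulation from invented constants; the scatter is artificial.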